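The constants used here were chosen freely.

The solid hands over 0.0217 mM s⁻¹ at the very most, less than the 0.238 mM s⁻¹ the catalyst could turn over in a solution held at saturation, and the dispute over this flask is which of these two rates counts.

    solid substrate ⇌ starting material, rate k1*(cs1 - [starting material]) while solid is left; crystals form when [starting material] > cs1 (cs1 = 0.72 mM, k1 = 0.0301 s⁻¹)
    catalyst intermediate A → free catalyst + target (k2 = 1150 s⁻¹)
    catalyst intermediate B → free catalyst + second product (k3 = 2200 s⁻¹)
    starting material + free catalyst ⇌ catalyst intermediate A (K4 = 1100 M⁻¹, k4 = 1.05 × 10⁷ M⁻¹ s⁻¹)
    second substrate + protic impurity → quenched substrate (k5 = 582 M⁻¹ s⁻¹)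
    second substrate + free catalyst ⇌ catalyst intermediate B (K6 = 730 M⁻¹, k6 = 2.86 × 10⁵ M⁻¹ s⁻¹)

solid substrate 1.0 mM; second substrate 1.00 equiv; protic impurity 0.100 mM; free catalyst 0.05 mol%; time 12 s

- solid, in amounts per volume of the solution: solid substrate
- at the start none of the solid substrate is in solution
- starting material means what is dissolved; the solid is not counted in it
- run time (flask): 12 s

- target at 12 s, in percent of the solid substrate charged
- concentration of starting material in solution at 1.2 s, in percent of saturation
- the change that raises the amount of target at 12 s, in percent of the solid substrate charged most ("none" if none brings more than 2 percentage points) (cedar / ash / elm / none)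
- amount of target at 12 s, in percent of the solid substrate charged, after cedar

- cedar: doubling the solubility in step 1, all else as stated
- ash: doubling the dissolution coefficient of step 1, all else as stated
- elm: doubling the amount of free catalyst, all else as stated

The catalyst view says that a loading of 0.05 mol% is what runs short: the solution stands near its solubility of 0.72 mM, the charge is through in 4.20 s, and elm is the change to make.

I hold the feed view, because a solution kept that full would lose starting material faster than the solid replaces it, so I follow the dissolved pool instead. While c(starting material) is low, the catalyst removes it in a pseudo-first-order way. The Michaelis constant, in which the return of catalyst intermediate A and its forward step both count, is 1.02 mM, and so the capture constant, with the catalyst counted as free, is 0.564 s⁻¹. The hand-over ratio H is 18.8, the capture constant over the dissolution coefficient, and control passes from catalyst to solid as H rises through one.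

Because H stands well above one, dissolving is the rate-limiting step, and c(starting material) levels at the solubility divided by one plus H. Target then grows at 0.0206 mM s⁻¹ after a lag of 1.68 s, the reciprocal of capture constant plus dissolution coefficient. This gives me y = 21.2 % and sat = 2.58 %. The same formula gains 21 percentage points for cedar, 20 points for ash and 2.3 points for elm, so I name cedar, with yb = 42.4 %.

The forecast takes the feed side, saying “dissolution limits the run”, and gives y = 20.9 %, sat = 2.7 %, best = cedar and yb = 41.7 %. Its y lies a little under mine and its sat a little over.

The simulation of the flask gives y = 20.9 %, sat = 2.66 %, best = cedar and yb = 41.5 %, with gains of 21 points for cedar, 19 points for ash and 2.5 points for elm. The feed view stands in this flask, and the catalyst view keeps the region of H well below one, where the formula above puts the pool near solubility.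

In the flask at 12.0 s, free catalyst reads 94.0 %, which brings H to 17.7 and puts the pool at 3.86 % of the solid charged, beside a reading of 3.88 %. In the neighbour flask charged with 4.00 equiv of second substrate, free catalyst reads 84.6 % at 12.0 s, so H falls to 15.9 and the same reckoning gives 20.4 %. That neighbour flask gave 20.2 % of target.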